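**Retrosynthetic overview**

1. Target 28 ⇐ global desilylation and retentive Br→CH3 exchange ⇐ (Z)-bromoalkene 26 ⇐ primary alkylzinc 25 (fragment A, from iodide 8) + 1,1-dibromoalkene 24 (fragment B). The union forms the C7–C8 bond of the nonadienyl chain (chain locants: C1 on lactone C5, C9 on the cyclohexane CH) by trans-selective Negishi mono-alkylation.
2. Enabling feature: chain C7 is a trisubstituted olefinic carbon whose two carbon groups (CH3 and the C8H2–C9H2–cyclohexyl arm) differ only in being cis or trans to the C5H2 group on C6. Entered as CBr2 it has no configuration, and the cis C5H2 group makes the two C–Br bonds kinetically different, so the coupling itself decides the E geometry. The butenolide ring with its acidic C5–H tolerates a neutral organozinc.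
3. Fragment A: the cyclohexane ring is formed first, by enzymatic proton-initiated cyclization of (E)-geranylacetone (both ring stereocentres in one event, the tertiary oxygen held in a temporary dihydropyran ring). Ozonolysis then excises two carbons and leaves chain C8 as CH2OH, then CH2I.
4. Fragment B: anti-carbomagnesiation of propargyl alcohol sets the Z C2=C3 olefin, and CuI-catalysed opening of methyl (R)-glycidate brings in the lactone C5 stereocentre. The butenolide ring is closed by O-acylation/intramolecular Wittig with (triphenylphosphoranylidene)ketene, and the chain C6 aldehyde is converted into CBr2 (chain C7).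
5. Ring order: cyclohexane (with temporary dihydropyran) in fragment A, butenolide in fragment B; no ring is formed in or after the union.

Key step: step 15

Assumption: the cyclase is taken to fold (E)-geranylacetone as it folds the first ring of squalene, which gives the (4aS,8aS) enol ether 2 with the ring configuration the target requires.

**Fragment A**

Step 1
Reactants: 1 (E)-geranylacetone
Product: 2 (4aS,8aS)-2,5,5,8a-tetramethyl-4a,5,6,7,8,8a-hexahydro-4H-chromene
Conditions: squalene–hopene cyclase (recombinant Alicyclobacillus acidocaldarius enzyme, E. coli whole cells), citrate buffer pH 6, Triton X-100, 30 °C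
Reagents that add atoms: none
Why: Enzymatic proton-initiated polyene cyclization: the cyclase protonates the terminal isopropylidene of 1 in a chair fold, the 5,6-olefin adds anti and the ketone oxygen traps the tertiary cation, so both ring stereocentres (side chain trans to oxygen) are set in one event under control of the active site, with enol ether formation closing a temporary dihydropyran ring.

Step 2
Reactants: 2 (4aS,8aS)-2,5,5,8a-tetramethyl-4a,5,6,7,8,8a-hexahydro-4H-chromene
Product: 5 (1S,2S)-2-(2-hydroxyethyl)-1,3,3-trimethylcyclohexan-1-ol, via methoxy hydroperoxide 3 (not isolated), via acetoxy aldehyde 4 (not isolated)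
Conditions: O3, CH2Cl2/MeOH, −78 °C; Me2S, −78 → 23 °C; solvent switch; LiAlH4, THF, 0 → 23 °C
Reagents that add atoms: ozone, [O-][O+]=O
Why: Ozonolysis cleaves only the electron-rich enol ether double bond, Me2S reduces the methanol-trapped carbonyl oxide to the aldehyde, and LiAlH4 reduces the aldehyde and the tertiary acetate left on the ring oxygen, so the two former ketone-side carbons leave as ethanol and the ring stereocentres are untouched.

Step 3
Reactants: 5 (1S,2S)-2-(2-hydroxyethyl)-1,3,3-trimethylcyclohexan-1-ol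
Product: 6 triethyl{2-[(1S,2S)-2,6,6-trimethyl-2-(triethylsilyloxy)cyclohexyl]ethoxy}silane
Conditions: Et3SiOTf, 2,6-lutidine, CH2Cl2, −78 → 0 °C
Reagents that add atoms: triethylsilyl trifluoromethanesulfonate, CC[Si](CC)(CC)OS(=O)(=O)C(F)(F)F
Why: Silylation with a silyl triflate and a hindered pyridine base is reactive enough for the tertiary carbinol and protects both hydroxyls.

Step 4
Reactants: 6 triethyl{2-[(1S,2S)-2,6,6-trimethyl-2-(triethylsilyloxy)cyclohexyl]ethoxy}silane
Product: 7 2-[(1S,2S)-2,6,6-trimethyl-2-(triethylsilyloxy)cyclohexyl]ethan-1-ol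
Conditions: pyridinium p-toluenesulfonate (cat.), MeOH/CH2Cl2, 0 °C
Reagents that add atoms: none
Why: Acid-catalysed methanolysis (selective desilylation) removes the unhindered primary triethylsilyl ether far faster than the hindered tertiary one.

Step 5
Reactants: 7 2-[(1S,2S)-2,6,6-trimethyl-2-(triethylsilyloxy)cyclohexyl]ethan-1-ol
Product: 8 triethyl{[(1S,2S)-2-(2-iodoethyl)-1,3,3-trimethylcyclohexyl]oxy}silane
Conditions: I2, PPh3, imidazole, CH2Cl2, 0 °C
Reagents that add atoms: iodine, II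
Why: Appel-type iodination: iodide displaces the primary alkoxyphosphonium ion in an SN2 reaction, and the silylated tertiary oxygen cannot compete by closing a tetrahydrofuran.

**Fragment B**

Step 6
Reactants: 9 prop-2-yn-1-ol; 10 [2-(1,3-dioxolan-2-yl)ethyl]magnesium bromide
Product: 12 (2Z)-2-[2-(1,3-dioxolan-2-yl)ethyl]-3-iodoprop-2-en-1-ol, via magnesacycle 11 (not isolated)
Conditions: CuI (10 mol%), THF, −10 → 23 °C; then I2, −78 → 0 °C
Reagents that add atoms: iodine, II
Why: Copper-catalysed anti-carbomagnesiation of a propargylic alcohol: the alkyl group adds to the carbinol-proximal alkyne carbon and magnesium ends on the terminal carbon cis to CH2O in a five-membered alkoxide chelate, so iodinolysis with retention fixes the Z configuration of the future C2=C3 olefin.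

Step 7
Reactants: 12 (2Z)-2-[2-(1,3-dioxolan-2-yl)ethyl]-3-iodoprop-2-en-1-ol
Product: 13 tert-butyl({(2Z)-2-[2-(1,3-dioxolan-2-yl)ethyl]-3-iodoprop-2-en-1-yl}oxy)diphenylsilane
Conditions: t-BuPh2SiCl, imidazole, DMF, 23 °C
Reagents that add atoms: tert-butyl(chloro)diphenylsilane, CC(C)(C)[Si](Cl)(c1ccccc1)c1ccccc1
Why: Standard silylation of a primary allylic alcohol; the acid-stable, slowly migrating tert-butyldiphenylsilyl group is chosen to survive steps 8 to 16.

Step 8
Reactants: 13 tert-butyl({(2Z)-2-[2-(1,3-dioxolan-2-yl)ethyl]-3-iodoprop-2-en-1-yl}oxy)diphenylsilane; 14 methyl (2R)-oxirane-2-carboxylate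
Product: 17 methyl (2R,4Z)-5-({[tert-butyl(diphenyl)silyl]oxy}methyl)-7-(1,3-dioxolan-2-yl)-2-hydroxyhept-4-enoate, via alkenyllithium 15 (not isolated), via alkenylmagnesium bromide 16 (not isolated)
Conditions: t-BuLi (2.1 equiv), Et2O, −78 °C; MgBr2·OEt2, −78 → −40 °C; CuI (10 mol%), 14, THF, −40 → −10 °C
Reagents that add atoms: none
Why: Iodine–lithium exchange with retention, immediate transmetalation to magnesium (which forestalls a 1,4-silyl shift) and CuI-catalysed SN2 opening of the glycidic ester at its unsubstituted CH2 carbon join chain C1 to C2 with the Z-olefin intact, and the untouched stereocentre of 14 becomes the (R) lactone C5 centre.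

Step 9
Reactants: 17 methyl (2R,4Z)-5-({[tert-butyl(diphenyl)silyl]oxy}methyl)-7-(1,3-dioxolan-2-yl)-2-hydroxyhept-4-enoate
Product: 18 (2R,4Z)-5-({[tert-butyl(diphenyl)silyl]oxy}methyl)-7-(1,3-dioxolan-2-yl)-2-hydroxy-N-methoxy-N-methylhept-4-enamide
Conditions: MeNH(OMe)·HCl, i-PrMgCl, THF, −20 → 0 °C
Reagents that add atoms: N,O-dimethylhydroxylamine hydrochloride, CNOC.Cl
Why: Aminolysis of the methyl ester by the chloromagnesium amide of N,O-dimethylhydroxylamine gives the N-methoxy-N-methylamide (Weinreb amide), the neighbouring magnesium alkoxide being inert under these conditions.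

Step 10
Reactants: 18 (2R,4Z)-5-({[tert-butyl(diphenyl)silyl]oxy}methyl)-7-(1,3-dioxolan-2-yl)-2-hydroxy-N-methoxy-N-methylhept-4-enamide
Product: 19 (3R,5Z)-6-({[tert-butyl(diphenyl)silyl]oxy}methyl)-8-(1,3-dioxolan-2-yl)-3-hydroxy-1-(methoxymethoxy)oct-5-en-2-one
Conditions: Bu3SnCH2OCH2OCH3, n-BuLi, THF, −78 °C; then 18, −78 °C; NH4Cl (aq.)
Reagents that add atoms: tributyl[(methoxymethoxy)methyl]stannane, CCCC[Sn](CCCC)(CCCC)COCOC
Why: Tin–lithium exchange gives (methoxymethoxy)methyllithium, which adds once to the N-methoxy-N-methylamide because the chelated tetrahedral intermediate survives until the quench (Weinreb ketone synthesis), one further equivalent being spent on the free hydroxyl.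

Step 11
Reactants: 19 (3R,5Z)-6-({[tert-butyl(diphenyl)silyl]oxy}methyl)-8-(1,3-dioxolan-2-yl)-3-hydroxy-1-(methoxymethoxy)oct-5-en-2-one
Product: 21 (5R)-5-[(2Z)-3-({[tert-butyl(diphenyl)silyl]oxy}methyl)-5-(1,3-dioxolan-2-yl)pent-2-en-1-yl]-4-[(methoxymethoxy)methyl]furan-2(5H)-one, via acyl ylide 20 (not isolated)
Conditions: Ph3P=C=C=O, toluene, 90 °C
Reagents that add atoms: (triphenylphosphoranylidene)ketene, O=C=C=P(c1ccccc1)(c1ccccc1)c1ccccc1
Why: The secondary hydroxyl adds to the cumulated ylide to give an ester-stabilised phosphorus ylide that closes onto the adjacent ketone by an intramolecular Wittig reaction, which forms the five-membered butenolide ring regiospecifically without breaking a bond at the stereocentre.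

Step 12
Reactants: 21 (5R)-5-[(2Z)-3-({[tert-butyl(diphenyl)silyl]oxy}methyl)-5-(1,3-dioxolan-2-yl)pent-2-en-1-yl]-4-[(methoxymethoxy)methyl]furan-2(5H)-one
Product: 22 (4Z)-4-({[tert-butyl(diphenyl)silyl]oxy}methyl)-6-[(2R)-3-(hydroxymethyl)-5-oxo-2,5-dihydrofuran-2-yl]hex-4-enal
Conditions: 3 M HCl (aq.)/THF, 45 °C
Reagents that add atoms: water, O
Why: Acid-catalysed acetal hydrolysis releases the aldehyde from the 1,3-dioxolane and the alcohol from the methoxymethyl ether, while the tert-butyldiphenylsilyl ether, the lactone and the trisubstituted olefin should be stable to dilute aqueous mineral acid.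

Step 13
Reactants: 22 (4Z)-4-({[tert-butyl(diphenyl)silyl]oxy}methyl)-6-[(2R)-3-(hydroxymethyl)-5-oxo-2,5-dihydrofuran-2-yl]hex-4-enal
Product: 23 (4Z)-4-({[tert-butyl(diphenyl)silyl]oxy}methyl)-6-[(2R)-3-({[tert-butyl(dimethyl)silyl]oxy}methyl)-5-oxo-2,5-dihydrofuran-2-yl]hex-4-enal
Conditions: t-BuMe2SiCl, imidazole, CH2Cl2, 0 → 23 °C
Reagents that add atoms: tert-butyldimethylsilyl chloride, CC(C)(C)[Si](C)(C)Cl
Why: Silylation of the only hydroxyl; the aldehyde is inert to the silyl chloride and imidazole.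

Step 14
Reactants: 23 (4Z)-4-({[tert-butyl(diphenyl)silyl]oxy}methyl)-6-[(2R)-3-({[tert-butyl(dimethyl)silyl]oxy}methyl)-5-oxo-2,5-dihydrofuran-2-yl]hex-4-enal
Product: 24 (5R)-5-[(2Z)-7,7-dibromo-3-({[tert-butyl(diphenyl)silyl]oxy}methyl)hepta-2,6-dien-1-yl]-4-({[tert-butyl(dimethyl)silyl]oxy}methyl)furan-2(5H)-one
Conditions: CBr4, PPh3, Zn dust, CH2Cl2, 23 °C (ylide preformed); then 23, 0 → 23 °C
Reagents that add atoms: tetrabromomethane, BrC(Br)(Br)Br
Why: Ramirez (Corey–Fuchs) dibromoolefination with the preformed, zinc-generated ylide converts the aldehyde into the configuration-free 1,1-dibromoalkene under neutral conditions that spare the lactone and the silyl ethers.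

**Union and endgame**

Step 15
Reactants: 8 triethyl{[(1S,2S)-2-(2-iodoethyl)-1,3,3-trimethylcyclohexyl]oxy}silane; 24 (5R)-5-[(2Z)-7,7-dibromo-3-({[tert-butyl(diphenyl)silyl]oxy}methyl)hepta-2,6-dien-1-yl]-4-({[tert-butyl(dimethyl)silyl]oxy}methyl)furan-2(5H)-one
Product: 26 (5R)-5-[(2Z,6Z)-7-bromo-3-({[tert-butyl(diphenyl)silyl]oxy}methyl)-9-[(1S,2S)-2,6,6-trimethyl-2-(triethylsilyloxy)cyclohexyl]nona-2,6-dien-1-yl]-4-({[tert-butyl(dimethyl)silyl]oxy}methyl)furan-2(5H)-one, via alkylzinc iodide 25 (not isolated)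
Conditions: 8, Zn dust, LiCl, THF, 40 °C; then 24, PdCl2(DPEphos) (5 mol%; DPEphos = bis[2-(diphenylphosphino)phenyl] ether), THF/DMF, 0 → 23 °C
Reagents that add atoms: none
Why: Zinc inserts into the primary C–I bond of 8 to give the non-basic alkylzinc 25; zerovalent palladium then adds oxidatively to the C–Br bond of 24 that lies trans to the C5H2 group (the cis C–Br is shielded by that allylic CH2), and transmetalation from zinc followed by reductive elimination forms the C7–C8 bond. The closest known reaction type is the trans-selective Negishi mono-alkylation of 1,1-dibromo-1-alkenes with alkylzinc halides under wide-bite-angle bisphosphine–palladium catalysis. No ring is closed in this step. No stereocentre is created, but the olefin configuration is decided here: the C8 arm enters trans to C5 and the bromine left behind is cis, so the later retentive exchange of Br for CH3 can only give the E-olefin. The step needs site selectivity between the two C–Br bonds and arrest after one substitution; both are secured by the cis C5H2 group, which retards oxidative addition into the remaining, more hindered and more electron-rich bromoalkene, while fast reductive elimination from the chelating-diphosphine complex should outrun β-hydride elimination. The organozinc is too weakly basic to touch the epimerisable lactone C5–H, the unsaturated lactone or the silyl ethers, so no further protection is needed.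

Step 16
Reactants: 26 (5R)-5-[(2Z,6Z)-7-bromo-3-({[tert-butyl(diphenyl)silyl]oxy}methyl)-9-[(1S,2S)-2,6,6-trimethyl-2-(triethylsilyloxy)cyclohexyl]nona-2,6-dien-1-yl]-4-({[tert-butyl(dimethyl)silyl]oxy}methyl)furan-2(5H)-one
Product: 27 (5R)-5-[(2Z,6E)-3-({[tert-butyl(diphenyl)silyl]oxy}methyl)-7-methyl-9-[(1S,2S)-2,6,6-trimethyl-2-(triethylsilyloxy)cyclohexyl]nona-2,6-dien-1-yl]-4-({[tert-butyl(dimethyl)silyl]oxy}methyl)furan-2(5H)-one
Conditions: Me2Zn, Pd(P(t-Bu)3)2 (5 mol%), THF, 23 °C
Reagents that add atoms: dimethylzinc, C[Zn]C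
Why: Negishi methylation with the bulky, electron-rich Pd(P(t-Bu)3)2 catalyst exchanges the remaining C–Br bond for C–CH3 with retention of configuration, which should deliver the E-trisubstituted olefin.

Step 17
Reactants: 27 (5R)-5-[(2Z,6E)-3-({[tert-butyl(diphenyl)silyl]oxy}methyl)-7-methyl-9-[(1S,2S)-2,6,6-trimethyl-2-(triethylsilyloxy)cyclohexyl]nona-2,6-dien-1-yl]-4-({[tert-butyl(dimethyl)silyl]oxy}methyl)furan-2(5H)-one
Product: 28 (5R)-4-(hydroxymethyl)-5-{(2Z,6E)-3-(hydroxymethyl)-9-[(1S,2S)-2-hydroxy-2,6,6-trimethylcyclohexyl]-7-methylnona-2,6-dien-1-yl}furan-2(5H)-one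
Conditions: HF·pyridine, pyridine, THF, 0 → 23 °C
Reagents that add atoms: none
Why: Fluoride-mediated global desilylation under buffered, weakly acidic conditions removes all three silyl ethers and should neither epimerise the lactone C5–H nor dehydrate the tertiary alcohol.

**Compound list**

1 | (5E)-6,10-dimethylundeca-5,9-dien-2-one ((E)-geranylacetone) | CC(=O)CC/C=C(\C)CCC=C(C)C | starting material
2 | (4aS,8aS)-2,5,5,8a-tetramethyl-4a,5,6,7,8,8a-hexahydro-4H-chromene | CC1=CC[C@H]2C(C)(C)CCC[C@]2(C)O1 | intermediate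
3 | (1S,2S)-2-(2-hydroperoxy-2-methoxyethyl)-1,3,3-trimethylcyclohexyl acetate (both epimers at the peroxyacetal carbon) | COC(OO)C[C@H]1C(C)(C)CCC[C@]1(C)OC(C)=O | intermediate
4 | (1S,2S)-1,3,3-trimethyl-2-(2-oxoethyl)cyclohexyl acetate | O=CC[C@H]1C(C)(C)CCC[C@]1(C)OC(C)=O | intermediate
5 | (1S,2S)-2-(2-hydroxyethyl)-1,3,3-trimethylcyclohexan-1-ol | OCC[C@H]1C(C)(C)CCC[C@]1(C)O | intermediate
6 | triethyl{2-[(1S,2S)-2,6,6-trimethyl-2-(triethylsilyloxy)cyclohexyl]ethoxy}silane | CC[Si](CC)(CC)OCC[C@H]1C(C)(C)CCC[C@]1(C)O[Si](CC)(CC)CC | intermediate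
7 | 2-[(1S,2S)-2,6,6-trimethyl-2-(triethylsilyloxy)cyclohexyl]ethan-1-ol | OCC[C@H]1C(C)(C)CCC[C@]1(C)O[Si](CC)(CC)CC | intermediate
8 | triethyl{[(1S,2S)-2-(2-iodoethyl)-1,3,3-trimethylcyclohexyl]oxy}silane | ICC[C@H]1C(C)(C)CCC[C@]1(C)O[Si](CC)(CC)CC | intermediate
9 | prop-2-yn-1-ol | C#CCO | starting material
10 | [2-(1,3-dioxolan-2-yl)ethyl]magnesium bromide | Br[Mg]CCC1OCCO1 | starting material
11 | 4-[2-(1,3-dioxolan-2-yl)ethyl]-2,5-dihydro-1,2-oxamagnesole (chelated alkenylmagnesium alkoxide) | C1(CCC2OCCO2)=C[Mg]OC1 | intermediate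
12 | (2Z)-2-[2-(1,3-dioxolan-2-yl)ethyl]-3-iodoprop-2-en-1-ol | OC/C(CCC1OCCO1)=C\I | intermediate
13 | tert-butyl({(2Z)-2-[2-(1,3-dioxolan-2-yl)ethyl]-3-iodoprop-2-en-1-yl}oxy)diphenylsilane | CC(C)(C)[Si](OC/C(CCC1OCCO1)=C\I)(c1ccccc1)c1ccccc1 | intermediate
14 | methyl (2R)-oxirane-2-carboxylate | COC(=O)[C@H]1CO1 | starting material
15 | {(1Z)-3-{[tert-butyl(diphenyl)silyl]oxy}-2-[2-(1,3-dioxolan-2-yl)ethyl]prop-1-en-1-yl}lithium | [Li]/C=C(/CCC1OCCO1)CO[Si](c1ccccc1)(c1ccccc1)C(C)(C)C | intermediate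
16 | bromo{(1Z)-3-{[tert-butyl(diphenyl)silyl]oxy}-2-[2-(1,3-dioxolan-2-yl)ethyl]prop-1-en-1-yl}magnesium | Br[Mg]/C=C(/CCC1OCCO1)CO[Si](c1ccccc1)(c1ccccc1)C(C)(C)C | intermediate
17 | methyl (2R,4Z)-5-({[tert-butyl(diphenyl)silyl]oxy}methyl)-7-(1,3-dioxolan-2-yl)-2-hydroxyhept-4-enoate | COC(=O)[C@H](O)C/C=C(/CCC1OCCO1)CO[Si](c1ccccc1)(c1ccccc1)C(C)(C)C | intermediate
18 | (2R,4Z)-5-({[tert-butyl(diphenyl)silyl]oxy}methyl)-7-(1,3-dioxolan-2-yl)-2-hydroxy-N-methoxy-N-methylhept-4-enamide | CON(C)C(=O)[C@H](O)C/C=C(/CCC1OCCO1)CO[Si](c1ccccc1)(c1ccccc1)C(C)(C)C | intermediate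
19 | (3R,5Z)-6-({[tert-butyl(diphenyl)silyl]oxy}methyl)-8-(1,3-dioxolan-2-yl)-3-hydroxy-1-(methoxymethoxy)oct-5-en-2-one | COCOCC(=O)[C@H](O)C/C=C(/CCC1OCCO1)CO[Si](c1ccccc1)(c1ccccc1)C(C)(C)C | intermediate
20 | (3R,5Z)-6-({[tert-butyl(diphenyl)silyl]oxy}methyl)-8-(1,3-dioxolan-2-yl)-1-(methoxymethoxy)-2-oxooct-5-en-3-yl (triphenylphosphoranylidene)acetate | COCOCC(=O)[C@H](OC(=O)C=P(c1ccccc1)(c1ccccc1)c1ccccc1)C/C=C(/CCC1OCCO1)CO[Si](c1ccccc1)(c1ccccc1)C(C)(C)C | intermediate
21 | (5R)-5-[(2Z)-3-({[tert-butyl(diphenyl)silyl]oxy}methyl)-5-(1,3-dioxolan-2-yl)pent-2-en-1-yl]-4-[(methoxymethoxy)methyl]furan-2(5H)-one | COCOCC1=CC(=O)O[C@@H]1C/C=C(/CCC1OCCO1)CO[Si](c1ccccc1)(c1ccccc1)C(C)(C)C | intermediate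
22 | (4Z)-4-({[tert-butyl(diphenyl)silyl]oxy}methyl)-6-[(2R)-3-(hydroxymethyl)-5-oxo-2,5-dihydrofuran-2-yl]hex-4-enal | O=CCC/C(CO[Si](c1ccccc1)(c1ccccc1)C(C)(C)C)=C/C[C@H]1OC(=O)C=C1CO | intermediate
23 | (4Z)-4-({[tert-butyl(diphenyl)silyl]oxy}methyl)-6-[(2R)-3-({[tert-butyl(dimethyl)silyl]oxy}methyl)-5-oxo-2,5-dihydrofuran-2-yl]hex-4-enal | O=CCC/C(CO[Si](c1ccccc1)(c1ccccc1)C(C)(C)C)=C/C[C@H]1OC(=O)C=C1CO[Si](C)(C)C(C)(C)C | intermediate
24 | (5R)-5-[(2Z)-7,7-dibromo-3-({[tert-butyl(diphenyl)silyl]oxy}methyl)hepta-2,6-dien-1-yl]-4-({[tert-butyl(dimethyl)silyl]oxy}methyl)furan-2(5H)-one | BrC(Br)=CCC/C(CO[Si](c1ccccc1)(c1ccccc1)C(C)(C)C)=C/C[C@H]1OC(=O)C=C1CO[Si](C)(C)C(C)(C)C | intermediate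
25 | iodo{2-[(1S,2S)-2,6,6-trimethyl-2-(triethylsilyloxy)cyclohexyl]ethyl}zinc | I[Zn]CC[C@H]1C(C)(C)CCC[C@]1(C)O[Si](CC)(CC)CC | intermediate
26 | (5R)-5-[(2Z,6Z)-7-bromo-3-({[tert-butyl(diphenyl)silyl]oxy}methyl)-9-[(1S,2S)-2,6,6-trimethyl-2-(triethylsilyloxy)cyclohexyl]nona-2,6-dien-1-yl]-4-({[tert-butyl(dimethyl)silyl]oxy}methyl)furan-2(5H)-one | Br/C(CC[C@H]1C(C)(C)CCC[C@]1(C)O[Si](CC)(CC)CC)=C\CC/C(CO[Si](c1ccccc1)(c1ccccc1)C(C)(C)C)=C/C[C@H]1OC(=O)C=C1CO[Si](C)(C)C(C)(C)C | intermediate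
27 | (5R)-5-[(2Z,6E)-3-({[tert-butyl(diphenyl)silyl]oxy}methyl)-7-methyl-9-[(1S,2S)-2,6,6-trimethyl-2-(triethylsilyloxy)cyclohexyl]nona-2,6-dien-1-yl]-4-({[tert-butyl(dimethyl)silyl]oxy}methyl)furan-2(5H)-one | C/C(CC[C@H]1C(C)(C)CCC[C@]1(C)O[Si](CC)(CC)CC)=C\CC/C(CO[Si](c1ccccc1)(c1ccccc1)C(C)(C)C)=C/C[C@H]1OC(=O)C=C1CO[Si](C)(C)C(C)(C)C | intermediate
28 | (5R)-4-(hydroxymethyl)-5-{(2Z,6E)-3-(hydroxymethyl)-9-[(1S,2S)-2-hydroxy-2,6,6-trimethylcyclohexyl]-7-methylnona-2,6-dien-1-yl}furan-2(5H)-one | C/C(=C\CC/C(=C/C[C@H]1OC(=O)C=C1CO)CO)CC[C@H]1C(C)(C)CCC[C@]1(C)O | target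

**Step count**

Total: 17 steps. Longest linear sequence: 12 steps (steps 6 to 17, from 9 and 10 to 28); fragment A joins after 5 steps.

**Steps most likely to fail**

Step 15. The union may lose site selectivity (a second alkylation at the remaining C–Br bond), the alkylpalladium intermediate may be reduced by β-hydride elimination, or zinc insertion into the hindered iodide may stall. Fallback, which moves the union to the boron (Suzuki–Miyaura) manifold: from 8, iodine–lithium exchange (t-BuLi, Et2O, −78 °C) should give {2-[(1S,2S)-2,6,6-trimethyl-2-(triethylsilyloxy)cyclohexyl]ethyl}lithium F1. Trapping with B-methoxy-9-borabicyclo[3.3.1]nonane should give the lithium alkyl(methoxy)borinate F2. This ate complex would be coupled with 24 under Pd(dppf)Cl2 (dppf = 1,1'-bis(diphenylphosphino)ferrocene), AsPh3 and K3PO4 in DMF/THF at 23 °C, again at the less hindered trans C–Br bond, and the route is rejoined at 26.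

Step 1. The short substrate may be poorly accepted by the cyclase (low conversion, difficult two-phase work-up). Fallback, a racemic chemical cyclization followed by resolution: from 1, ClSO3H in 2-nitropropane at −78 °C should give the racemic trans-fused enol ether F3. The sequence of step 2 would carry it through the racemic methoxy hydroperoxide F4 and the racemic acetoxy aldehyde F5 to the racemic diol F6. Esterification of the primary hydroxyl with (S)-2-methoxy-2-phenylacetic acid (DCC, DMAP, CH2Cl2) and preparative HPLC would separate the ester of the (1S,2S) diol F7 from its diastereomer F8. K2CO3 in MeOH cleaves F7, and the route is rejoined at 5.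

Step 11. The carbinol centre may lose configuration by enolisation of the α-hydroxy ketone under the hot ylide conditions, or ring closure onto the doubly α-oxygenated ketone may be slow. Fallback, an intramolecular Horner–Wadsworth–Emmons reaction at low temperature: from 19, esterification with diethylphosphonoacetic acid (DCC, DMAP, CH2Cl2, 0 °C) should give the phosphonoacetate F9. It would be closed with LiCl and i-Pr2NEt in MeCN at 0 → 23 °C (Masamune–Roush conditions), and the route is rejoined at 21.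

**Further compounds**

F1 | step 15 | {2-[(1S,2S)-2,6,6-trimethyl-2-(triethylsilyloxy)cyclohexyl]ethyl}lithium | [Li]CC[C@H]1C(C)(C)CCC[C@]1(C)O[Si](CC)(CC)CC
F2 | step 15 | lithium 9-methoxy-9-{2-[(1S,2S)-2,6,6-trimethyl-2-(triethylsilyloxy)cyclohexyl]ethyl}-9-boranuidabicyclo[3.3.1]nonane | [Li+].CO[B-]1(CC[C@H]2C(C)(C)CCC[C@]2(C)O[Si](CC)(CC)CC)C2CCCC1CCC2
F3 | step 1 | rac-(4aS,8aS)-2,5,5,8a-tetramethyl-4a,5,6,7,8,8a-hexahydro-4H-chromene (racemate; one antipode drawn) | CC1=CC[C@H]2C(C)(C)CCC[C@]2(C)O1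
F4 | step 1 | rac-(1S,2S)-2-(2-hydroperoxy-2-methoxyethyl)-1,3,3-trimethylcyclohexyl acetate (racemate; one antipode drawn) | COC(OO)C[C@H]1C(C)(C)CCC[C@]1(C)OC(C)=O
F5 | step 1 | rac-(1S,2S)-1,3,3-trimethyl-2-(2-oxoethyl)cyclohexyl acetate (racemate; one antipode drawn) | O=CC[C@H]1C(C)(C)CCC[C@]1(C)OC(C)=O
F6 | step 1 | rac-(1S,2S)-2-(2-hydroxyethyl)-1,3,3-trimethylcyclohexan-1-ol (racemate; one antipode drawn) | OCC[C@H]1C(C)(C)CCC[C@]1(C)O
F7 | step 1 | 2-[(1S,2S)-2-hydroxy-2,6,6-trimethylcyclohexyl]ethyl (2S)-2-methoxy-2-phenylacetate | CO[C@H](C(=O)OCC[C@H]1C(C)(C)CCC[C@]1(C)O)c1ccccc1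
F8 | step 1 | 2-[(1R,2R)-2-hydroxy-2,6,6-trimethylcyclohexyl]ethyl (2S)-2-methoxy-2-phenylacetate | CO[C@H](C(=O)OCC[C@@H]1C(C)(C)CCC[C@@]1(C)O)c1ccccc1
F9 | step 11 | (3R,5Z)-6-({[tert-butyl(diphenyl)silyl]oxy}methyl)-8-(1,3-dioxolan-2-yl)-1-(methoxymethoxy)-2-oxooct-5-en-3-yl (diethoxyphosphoryl)acetate | COCOCC(=O)[C@H](OC(=O)CP(=O)(OCC)OCC)C/C=C(/CCC1OCCO1)CO[Si](c1ccccc1)(c1ccccc1)C(C)(C)C
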